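The ten-membered carbocycle is disconnected at C3–C4, the bond between the ketone carbon and the (4Z)-alkene (germacrane numbering). The key step exploits this cis-enone unit C3(=O)–C4=C5: an intramolecular Nozaki–Hiyama–Kishi reaction joins a (Z)-iodoalkene at C4 to an aldehyde at C3, closing the carbocycle last and carrying the Z geometry into the ring; oxidation then gives the enone. The precursor is an open chain on a preformed cis-disubstituted α-methylene-γ-butyrolactone ring (O–C6–C7–C11–C12), which together with the cis-alkene turns both chain ends toward each other. C10 comes from (R)-linalool, C8 from proline-catalysed α-oxygenation, C6/C7 from a syn-selective indium allylation–lactonisation.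

Key step: step 16

Remark on numbering: germacrane numbering is used throughout. C1/C2 are the ring CH2 groups, C3 the ketone carbon, C4=C5 the ring alkene, C15 the hydroxymethyl carbon, C6 the lactone O–CH, C7 the lactone CH, C8 the ester-bearing carbon, C10 the carbinol carbon (C14 its methyl), and C11/C12/C13 the lactone C=, C=O and =CH2.

Remark on descriptors: the CIP letters at C6 and C7 change along the route (iodine on C4, silyl ether on O8) while the spatial arrangement stays that of the target; the SMILES are authoritative.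

Assumption: (R)-(−)-linalool of high enantiomeric purity, methyl acrylate, but-2-yne-1,4-diol and angelic acid are purchased.

Step 1
Reactants: 1 (R)-(−)-linalool
Product: 2 (3R)-3,7-dimethyl-3-(triethylsilyloxy)octa-1,6-diene
Conditions: TESOTf, 2,6-lutidine, CH2Cl2, −78 to 0 °C
Reagents that add atoms: triethylsilyl triflate, CC[Si](CC)(CC)OS(=O)(=O)C(F)(F)F
Why: Silylation of the tertiary alcohol with the silyl triflate masks O10 (the later aldehydes would otherwise close to lactols); C10 is taken unchanged from the chiral pool.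

Step 2
Reactants: 2 (3R)-3,7-dimethyl-3-(triethylsilyloxy)octa-1,6-diene
Product: 3 (4R)-4,8-dimethyl-4-(triethylsilyloxy)non-7-enal
Conditions: Rh(acac)(CO)2 (1 mol%), BiPhePhos (2 mol%), CO/H2 (1:1, 10 bar), toluene, 60 °C
Reagents that add atoms: carbon monoxide, [C-]#[O+]
Why: Rhodium-catalysed hydroformylation should act only on the monosubstituted vinyl group (the quaternary neighbour excludes the branched isomer and the trisubstituted alkene is inert), adding C7 as the linear aldehyde.

Step 3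
Reactants: 3 (4R)-4,8-dimethyl-4-(triethylsilyloxy)non-7-enal
Product: 5 (2R,4R)-4,8-dimethyl-2-(phenylaminooxy)-4-(triethylsilyloxy)non-7-en-1-ol, via aminoxy aldehyde 4 (not isolated)
Conditions: PhNO, L-proline (20 mol%), DMSO, rt; then NaBH4, EtOH, 0 °C
Reagents that add atoms: nitrosobenzene, O=Nc1ccccc1
Why: Proline-catalysed enamine α-aminoxylation (O-selective nitroso aldol) should set C8 as R, because L-proline delivers the electrophile to the enamine face held by its carboxylic acid, and the labile α-oxy aldehyde is reduced in the same flask.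

Step 4
Reactants: 5 (2R,4R)-4,8-dimethyl-2-(phenylaminooxy)-4-(triethylsilyloxy)non-7-en-1-ol
Product: 6 (2R,4R)-4,8-dimethyl-4-(triethylsilyloxy)non-7-ene-1,2-diol
Conditions: Zn, AcOH, EtOH, rt
Reagents that add atoms: none
Why: Dissolving-metal reduction cleaves the weak N–O bond and should leave the alkene, the silyl ether and C8 untouched.

Step 5
Reactants: 6 (2R,4R)-4,8-dimethyl-4-(triethylsilyloxy)non-7-ene-1,2-diol
Product: 7 (2R,4R)-4,8-dimethyl-1,2,4-tris(triethylsilyloxy)non-7-ene
Conditions: TESCl, imidazole, DMAP (cat.), CH2Cl2, 0 °C to rt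
Reagents that add atoms: chlorotriethylsilane, CC[Si](Cl)(CC)CC
Why: Standard silylation of both hydroxyls; a non-chelating silyl ether on O8 is wanted for the facial selectivity of step 12.

Step 6
Reactants: 7 (2R,4R)-4,8-dimethyl-1,2,4-tris(triethylsilyloxy)non-7-ene
Product: 9 (2R,4R)-4,8-dimethyl-2,4-bis(triethylsilyloxy)non-7-enal, via alkoxysulfonium chloride 8 (not isolated)
Conditions: (COCl)2, DMSO, CH2Cl2, −78 to −40 °C; then Et3N, −78 to 0 °C
Reagents that add atoms: none
Why: Swern oxidation of a primary triethylsilyl ether: activated DMSO attacks only the least hindered silyl ether oxygen, so the primary OTES should go directly to the aldehyde while the secondary and tertiary OTES stay, and the low temperature guards C8 against epimerisation.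

Step 7
Reactants: 9 (2R,4R)-4,8-dimethyl-2,4-bis(triethylsilyloxy)non-7-enal; 10 methyl acrylate
Product: 11 methyl (4R,6R)-3-hydroxy-6,10-dimethyl-2-methylidene-4,6-bis(triethylsilyloxy)undec-9-enoate (both C3 epimers)
Conditions: DABCO (1 equiv), neat in 10, rt, 3–5 d
Reagents that add atoms: none
Why: Morita–Baylis–Hillman reaction, for which α-silyloxy aldehydes are activated acceptors; the new carbinol centre is unimportant because step 8 removes it.

Step 8
Reactants: 11 methyl (4R,6R)-3-hydroxy-6,10-dimethyl-2-methylidene-4,6-bis(triethylsilyloxy)undec-9-enoate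
Product: 12 methyl (2Z,4R,6R)-2-(bromomethyl)-6,10-dimethyl-4,6-bis(triethylsilyloxy)undeca-2,9-dienoate
Conditions: NBS, Me2S, CH2Cl2, 0 °C
Reagents that add atoms: N-bromosuccinimide, BrN1C(=O)CCC1=O
Why: Sulfonium activation of the allylic alcohol and SN2′ return of bromide should give the thermodynamically preferred trisubstituted enoate with the chain cis to CH2Br under neutral conditions that spare the silyl ethers.

Step 9
Reactants: 13 but-2-yne-1,4-diol
Product: 14 4-(tert-butyldiphenylsilyloxy)but-2-yn-1-ol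
Conditions: TBDPSCl (0.33 equiv), imidazole, THF/DMF, 0 °C
Reagents that add atoms: tert-butylchlorodiphenylsilane, CC(C)(C)[Si](Cl)(c1ccccc1)c1ccccc1
Why: Statistical monosilylation with the diol in excess; the acid-stable TBDPS group is chosen so that O15 survives step 13.

Step 10
Reactants: 14 4-(tert-butyldiphenylsilyloxy)but-2-yn-1-ol
Product: 16 (2Z)-4-(tert-butyldiphenylsilyloxy)-3-iodobut-2-en-1-ol, via alkenylaluminate 15 (not isolated)
Conditions: Red-Al, THF, 0 °C; then I2, THF, −78 °C
Reagents that add atoms: iodine, II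
Why: Alkoxide-directed trans-hydroalumination of the propargylic alcohol puts aluminium on the distal alkyne carbon (C4) in a five-membered oxa-aluminacycle, and iodinolysis with retention should give the iodoalkene with iodine cis to the CH2OH carbon (C6), which fixes the later 4Z geometry.

Step 11
Reactants: 16 (2Z)-4-(tert-butyldiphenylsilyloxy)-3-iodobut-2-en-1-ol
Product: 17 (2Z)-4-(tert-butyldiphenylsilyloxy)-3-iodobut-2-enal
Conditions: MnO2, CH2Cl2, rt
Reagents that add atoms: none
Why: Manganese dioxide oxidises the allylic alcohol selectively and should not touch the alkenyl iodide or its geometry.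

Step 12
Reactants: 12 methyl (2Z,4R,6R)-2-(bromomethyl)-6,10-dimethyl-4,6-bis(triethylsilyloxy)undeca-2,9-dienoate; 17 (2Z)-4-(tert-butyldiphenylsilyloxy)-3-iodobut-2-enal
Product: 19 (4S,5R)-5-[(1Z)-3-(tert-butyldiphenylsilyloxy)-2-iodoprop-1-en-1-yl]-4-[(1R,3R)-3,7-dimethyl-1,3-bis(triethylsilyloxy)oct-6-en-1-yl]-3-methylideneoxolan-2-one, via hydroxy ester 18 (not isolated)
Conditions: In powder, DMF, 0 °C to rt; then PPTS (cat.), toluene, 60 °C
Reagents that add atoms: none
Why: Indium Barbier allylation through a closed chair transition state, in which the chain-cis allylindium should give the syn adduct and hence the cis lactone on closure of the only free hydroxyl (O6) onto the ester; C8 controls the face by allylic 1,3-strain (C8–H in the alkene plane, aldehyde anti to the C9 chain, non-chelating OTES outside), which should set C7 and C6 in the 7,8-anti arrangement of the target.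

Step 13
Reactants: 19 cis-lactone bis(triethylsilyl) ether
Product: 20 (4R,5R)-5-[(1Z)-3-(tert-butyldiphenylsilyloxy)-2-iodoprop-1-en-1-yl]-4-[(1R,3R)-1-hydroxy-3,7-dimethyl-3-(triethylsilyloxy)oct-6-en-1-yl]-3-methylideneoxolan-2-one
Conditions: PPTS, MeOH/CH2Cl2 (1:1), 0 °C
Reagents that add atoms: none
Why: Mild acid methanolysis should remove the secondary TES ether well before the hindered tertiary TES and the acid-stable TBDPS ether, and at 0 °C the freed 8-OH should not translactonise.

Step 14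
Reactants: 20 C8 alcohol; 21 angelic acid
Product: 23 (1R,3R)-1-[(2R,3R)-2-[(1Z)-3-(tert-butyldiphenylsilyloxy)-2-iodoprop-1-en-1-yl]-4-methylidene-5-oxooxolan-3-yl]-3,7-dimethyl-3-(triethylsilyloxy)oct-6-en-1-yl (2Z)-2-methylbut-2-enoate, via mixed anhydride 22 (not isolated)
Conditions: 2,4,6-trichlorobenzoyl chloride, Et3N, toluene, rt; then 20, 70 °C
Reagents that add atoms: none
Why: Yamaguchi esterification through the mixed anhydride without DMAP acylates the only free hydroxyl and is the usual way to keep the Z (angelate) geometry from isomerising to the tiglate.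

Step 15
Reactants: 23 angelate with the 2-methylprop-1-enyl terminus
Product: 25 (1R,3R)-1-[(2R,3R)-2-[(1Z)-3-(tert-butyldiphenylsilyloxy)-2-iodoprop-1-en-1-yl]-4-methylidene-5-oxooxolan-3-yl]-3-methyl-6-oxo-3-(triethylsilyloxy)hexyl (2Z)-2-methylbut-2-enoate, via ozonide 24 (not isolated)
Conditions: O3 (1 equiv, Sudan Red 7B as indicator), CH2Cl2, −78 °C; then PPh3, −78 °C to rt
Reagents that add atoms: ozone, [O-][O+]=O
Why: Ozone reacts fastest with the electron-rich trisubstituted alkene, so one equivalent should unmask the C3 aldehyde while the acrylate-type alkenes and the iodoalkene, all electron-poor, survive.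

Step 16
Reactants: 25 iodoalkenyl aldehyde
Product: 26 (4Z,6S,7R,8R,10R)-8-[(2Z)-2-methylbut-2-enoyloxy]-15-(tert-butyldiphenylsilyloxy)-3-hydroxy-10-(triethylsilyloxy)germacra-4,11(13)-dien-12,6-olide (both C3 epimers)
Conditions: CrCl2 (10 equiv), NiCl2 (0.1 equiv), DMSO/THF, rt, 2 mM, addition of 25 by syringe pump
Reagents that add atoms: none
Why: Nickel(0) formed in situ inserts into the C4–I bond with retention, the alkenyl group passes to chromium(III), and the alkenylchromium adds to the C3 aldehyde (Nozaki–Hiyama–Kishi reaction). The closest known reaction type is the NHK macrocyclisation of iodoalkenyl aldehydes to medium and large carbocycles. The ten-membered ring closes at C3–C4 in the 10-exo-trig mode. The new stereocentre C3 is not controlled and need not be, since step 17 oxidises it, while C4=C5 keeps the Z geometry fixed in step 10. The step needs ring closure over oligomerisation and attack on the aldehyde only; high dilution with slow addition, the turn imposed by the cis-lactone and the Z-alkene, and the inertness of organochromium(III) toward the lactone, the enoates and the silyl ethers should secure both.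

Step 17
Reactants: 26 macrocyclic allylic alcohol
Product: 27 (4Z,6S,7R,8R,10R)-8-[(2Z)-2-methylbut-2-enoyloxy]-15-(tert-butyldiphenylsilyloxy)-3-oxo-10-(triethylsilyloxy)germacra-4,11(13)-dien-12,6-olide
Conditions: Dess–Martin periodinane, NaHCO3, CH2Cl2, 0 °C to rt
Reagents that add atoms: none
Why: Dess–Martin oxidation of the only free (allylic) hydroxyl under buffered neutral conditions should give the enone from both C3 epimers.

Step 18
Reactants: 27 bis-silylated enone
Product: 28 CNP0181802.1, (4Z,6S,7R,8R,10R)-8-[(2Z)-2-methylbut-2-enoyloxy]-10,15-dihydroxy-3-oxogermacra-4,11(13)-dien-12,6-olide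
Conditions: HF·pyridine, pyridine, THF, 0 °C to rt
Reagents that add atoms: none
Why: Buffered HF·pyridine should cleave the tertiary TES and the primary TBDPS ethers without base, so that the α-methylene lactone, the enone and the angelate are left alone.

Compound list
1 | (R)-(−)-linalool, (3R)-3,7-dimethylocta-1,6-dien-3-ol | CC(C)=CCC[C@@](C)(O)C=C | starting material
2 | (3R)-3,7-dimethyl-3-(triethylsilyloxy)octa-1,6-diene | CC(C)=CCC[C@@](C)(O[Si](CC)(CC)CC)C=C | intermediate
3 | (4R)-4,8-dimethyl-4-(triethylsilyloxy)non-7-enal | CC(C)=CCC[C@@](C)(O[Si](CC)(CC)CC)CCC=O | intermediate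
4 | (2R,4R)-4,8-dimethyl-2-(phenylaminooxy)-4-(triethylsilyloxy)non-7-enal | CC(C)=CCC[C@@](C)(O[Si](CC)(CC)CC)C[C@@H](ONc1ccccc1)C=O | intermediate
5 | (2R,4R)-4,8-dimethyl-2-(phenylaminooxy)-4-(triethylsilyloxy)non-7-en-1-ol | CC(C)=CCC[C@@](C)(O[Si](CC)(CC)CC)C[C@@H](ONc1ccccc1)CO | intermediate
6 | (2R,4R)-4,8-dimethyl-4-(triethylsilyloxy)non-7-ene-1,2-diol | CC(C)=CCC[C@@](C)(O[Si](CC)(CC)CC)C[C@@H](O)CO | intermediate
7 | (2R,4R)-4,8-dimethyl-1,2,4-tris(triethylsilyloxy)non-7-ene | CC(C)=CCC[C@@](C)(O[Si](CC)(CC)CC)C[C@@H](O[Si](CC)(CC)CC)CO[Si](CC)(CC)CC | intermediate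
8 | {[(2R,4R)-4,8-dimethyl-2,4-bis(triethylsilyloxy)non-7-en-1-yl]oxy}dimethylsulfonium chloride | CC(C)=CCC[C@@](C)(O[Si](CC)(CC)CC)C[C@@H](O[Si](CC)(CC)CC)CO[S+](C)C.[Cl-] | intermediate
9 | (2R,4R)-4,8-dimethyl-2,4-bis(triethylsilyloxy)non-7-enal | CC(C)=CCC[C@@](C)(O[Si](CC)(CC)CC)C[C@@H](O[Si](CC)(CC)CC)C=O | intermediate
10 | methyl acrylate | C=CC(=O)OC | starting material
11 | methyl (4R,6R)-3-hydroxy-6,10-dimethyl-2-methylidene-4,6-bis(triethylsilyloxy)undec-9-enoate (C3 epimers) | CC(C)=CCC[C@@](C)(O[Si](CC)(CC)CC)C[C@@H](O[Si](CC)(CC)CC)C(O)C(=C)C(=O)OC | intermediate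
12 | methyl (2Z,4R,6R)-2-(bromomethyl)-6,10-dimethyl-4,6-bis(triethylsilyloxy)undeca-2,9-dienoate | CC(C)=CCC[C@@](C)(O[Si](CC)(CC)CC)C[C@@H](O[Si](CC)(CC)CC)/C=C(\CBr)C(=O)OC | intermediate
13 | but-2-yne-1,4-diol | OCC#CCO | starting material
14 | 4-(tert-butyldiphenylsilyloxy)but-2-yn-1-ol | OCC#CCO[Si](c1ccccc1)(c1ccccc1)C(C)(C)C | intermediate
15 | sodium 2,2-bis(2-methoxyethoxy)-3-[(tert-butyldiphenylsilyloxy)methyl]-2,5-dihydro-1,2-oxaaluminol-2-uide (cyclic alkenylaluminate) | [Na+].COCCO[Al-]1(OCCOC)OCC=C1CO[Si](c1ccccc1)(c1ccccc1)C(C)(C)C | intermediate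
16 | (2Z)-4-(tert-butyldiphenylsilyloxy)-3-iodobut-2-en-1-ol | OC/C=C(\I)CO[Si](c1ccccc1)(c1ccccc1)C(C)(C)C | intermediate
17 | (2Z)-4-(tert-butyldiphenylsilyloxy)-3-iodobut-2-enal | O=C/C=C(\I)CO[Si](c1ccccc1)(c1ccccc1)C(C)(C)C | intermediate
18 | methyl (3S,4R,5Z)-7-(tert-butyldiphenylsilyloxy)-3-[(1R,3R)-3,7-dimethyl-1,3-bis(triethylsilyloxy)oct-6-en-1-yl]-4-hydroxy-6-iodo-2-methylidenehept-5-enoate | CC(C)=CCC[C@@](C)(O[Si](CC)(CC)CC)C[C@@H](O[Si](CC)(CC)CC)[C@@H](C(=C)C(=O)OC)[C@@H](O)/C=C(\I)CO[Si](c1ccccc1)(c1ccccc1)C(C)(C)C | intermediate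
19 | (4S,5R)-5-[(1Z)-3-(tert-butyldiphenylsilyloxy)-2-iodoprop-1-en-1-yl]-4-[(1R,3R)-3,7-dimethyl-1,3-bis(triethylsilyloxy)oct-6-en-1-yl]-3-methylideneoxolan-2-one | CC(C)=CCC[C@@](C)(O[Si](CC)(CC)CC)C[C@@H](O[Si](CC)(CC)CC)[C@H]1C(=C)C(=O)O[C@H]1/C=C(\I)CO[Si](c2ccccc2)(c2ccccc2)C(C)(C)C | intermediate
20 | (4R,5R)-5-[(1Z)-3-(tert-butyldiphenylsilyloxy)-2-iodoprop-1-en-1-yl]-4-[(1R,3R)-1-hydroxy-3,7-dimethyl-3-(triethylsilyloxy)oct-6-en-1-yl]-3-methylideneoxolan-2-one | CC(C)=CCC[C@@](C)(O[Si](CC)(CC)CC)C[C@@H](O)[C@H]1C(=C)C(=O)O[C@H]1/C=C(\I)CO[Si](c2ccccc2)(c2ccccc2)C(C)(C)C | intermediate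
21 | angelic acid, (2Z)-2-methylbut-2-enoic acid | C/C=C(/C)C(=O)O | starting material
22 | (2Z)-2-methylbut-2-enoic 2,4,6-trichlorobenzoic anhydride | C/C=C(/C)C(=O)OC(=O)c1c(Cl)cc(Cl)cc1Cl | intermediate
23 | (1R,3R)-1-[(2R,3R)-2-[(1Z)-3-(tert-butyldiphenylsilyloxy)-2-iodoprop-1-en-1-yl]-4-methylidene-5-oxooxolan-3-yl]-3,7-dimethyl-3-(triethylsilyloxy)oct-6-en-1-yl (2Z)-2-methylbut-2-enoate | CC(C)=CCC[C@@](C)(O[Si](CC)(CC)CC)C[C@@H](OC(=O)/C(C)=C\C)[C@H]1C(=C)C(=O)O[C@H]1/C=C(\I)CO[Si](c2ccccc2)(c2ccccc2)C(C)(C)C | intermediate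
24 | secondary ozonide of 23 (3,3-dimethyl-1,2,4-trioxolan-5-yl in place of the 2-methylprop-1-enyl terminus) | CC1(C)OOC(CC[C@@](C)(O[Si](CC)(CC)CC)C[C@@H](OC(=O)/C(C)=C\C)[C@H]2C(=C)C(=O)O[C@H]2/C=C(\I)CO[Si](c3ccccc3)(c3ccccc3)C(C)(C)C)O1 | intermediate
25 | (1R,3R)-1-[(2R,3R)-2-[(1Z)-3-(tert-butyldiphenylsilyloxy)-2-iodoprop-1-en-1-yl]-4-methylidene-5-oxooxolan-3-yl]-3-methyl-6-oxo-3-(triethylsilyloxy)hexyl (2Z)-2-methylbut-2-enoate | O=CCC[C@@](C)(O[Si](CC)(CC)CC)C[C@@H](OC(=O)/C(C)=C\C)[C@H]1C(=C)C(=O)O[C@H]1/C=C(\I)CO[Si](c2ccccc2)(c2ccccc2)C(C)(C)C | intermediate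
26 | (4Z,6S,7R,8R,10R)-8-[(2Z)-2-methylbut-2-enoyloxy]-15-(tert-butyldiphenylsilyloxy)-3-hydroxy-10-(triethylsilyloxy)germacra-4,11(13)-dien-12,6-olide (C3 epimers) | C=C1C(=O)O[C@H]2/C=C(/CO[Si](c3ccccc3)(c3ccccc3)C(C)(C)C)C(O)CC[C@@](C)(O[Si](CC)(CC)CC)C[C@@H](OC(=O)/C(C)=C\C)[C@@H]12 | intermediate
27 | (4Z,6S,7R,8R,10R)-8-[(2Z)-2-methylbut-2-enoyloxy]-15-(tert-butyldiphenylsilyloxy)-3-oxo-10-(triethylsilyloxy)germacra-4,11(13)-dien-12,6-olide | C=C1C(=O)O[C@H]2/C=C(/CO[Si](c3ccccc3)(c3ccccc3)C(C)(C)C)C(=O)CC[C@@](C)(O[Si](CC)(CC)CC)C[C@@H](OC(=O)/C(C)=C\C)[C@@H]12 | intermediate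
28 | CNP0181802.1, (4Z,6S,7R,8R,10R)-8-[(2Z)-2-methylbut-2-enoyloxy]-10,15-dihydroxy-3-oxogermacra-4,11(13)-dien-12,6-olide | C=C1C(=O)O[C@H]2/C=C(/CO)C(=O)CC[C@@](C)(O)C[C@@H](OC(=O)/C(C)=C\C)[C@@H]12 | target

Total step count: 18. Longest linear sequence: 15 steps (steps 1–8 and 12–18; steps 9–11 make the aldehyde 17 in a side branch).

Steps most likely to fail

1. Step 16 (key ring closure). Oligomerisation may outrun the slow ten-membered closure, and the alkenyl–metal intermediate may be lost by protonation. The fallback closes the same C3–C4 bond as an acyl–alkenyl coupling and sets out from aldehyde 25. Pinnick oxidation (NaClO2, NaH2PO4, 2-methyl-2-butene) gives the iodo acid F1, and EtSH with EDC and DMAP gives the S-ethyl thioester F2. Hexamethylditin with Pd(PPh3)4 turns the iodoalkene into the alkenylstannane F3 with retention. A palladium-catalysed, copper(I)-mediated thioester–stannane coupling of the Liebeskind–Srogl type (Pd2(dba)3, tri(2-furyl)phosphine, copper(I) diphenylphosphinate, THF, high dilution) then forms the ring ketone directly and comes back to the route at enone 27, without steps 16 and 17.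

2. Step 12 (allylation–lactonisation). Facial selectivity with respect to C8 may be poor, or reversed by chelation if the C8 silyl ether is partly lost, giving the 7,8-syn cis-lactone. The fallback replaces substrate control by catalyst control and sets out from bromide 12. Miyaura-type borylation (B2pin2, Pd2(dba)3, toluene, 50 °C) gives the allylboronate F4. Its allylboration of aldehyde 17 under a chiral phosphoric acid (either enantiomer of TRIP, toluene, −30 °C) runs through a metal-free closed chair transition state and comes back to the route at hydroxy ester 18, which is lactonised to 19 as in step 12.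

3. Step 15 (unmasking of the C3 aldehyde). Over-oxidation may set in: ozone may start on the exocyclic methylene or the angelate before the trisubstituted alkene is consumed. The fallback sets out from 23 and uses osmium in place of ozone. Catalytic OsO4 with NMO (acetone/water) should dihydroxylate only the electron-rich trisubstituted alkene to the diol F5, and NaIO4 (THF/water) cleaves it and comes back to the route at aldehyde 25.

Further compounds
F1 | step 16 | (4R,6R)-6-[(2R,3R)-2-[(1Z)-3-(tert-butyldiphenylsilyloxy)-2-iodoprop-1-en-1-yl]-4-methylidene-5-oxooxolan-3-yl]-4-methyl-6-[(2Z)-2-methylbut-2-enoyloxy]-4-(triethylsilyloxy)hexanoic acid | OC(=O)CC[C@@](C)(O[Si](CC)(CC)CC)C[C@@H](OC(=O)/C(C)=C\C)[C@H]1C(=C)C(=O)O[C@H]1/C=C(\I)CO[Si](c2ccccc2)(c2ccccc2)C(C)(C)C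
F2 | step 16 | S-ethyl thioester of F1 | CCSC(=O)CC[C@@](C)(O[Si](CC)(CC)CC)C[C@@H](OC(=O)/C(C)=C\C)[C@H]1C(=C)C(=O)O[C@H]1/C=C(\I)CO[Si](c2ccccc2)(c2ccccc2)C(C)(C)C
F3 | step 16 | S-ethyl thioester F2 with trimethylstannyl in place of iodine (same alkene geometry) | CCSC(=O)CC[C@@](C)(O[Si](CC)(CC)CC)C[C@@H](OC(=O)/C(C)=C\C)[C@H]1C(=C)C(=O)O[C@H]1/C=C(\[Sn](C)(C)C)CO[Si](c2ccccc2)(c2ccccc2)C(C)(C)C
F4 | step 12 | methyl (2E,4R,6R)-6,10-dimethyl-2-[(4,4,5,5-tetramethyl-1,3,2-dioxaborolan-2-yl)methyl]-4,6-bis(triethylsilyloxy)undeca-2,9-dienoate (chain cis to CH2B as in 12) | CC(C)=CCC[C@@](C)(O[Si](CC)(CC)CC)C[C@@H](O[Si](CC)(CC)CC)/C=C(\CB1OC(C)(C)C(C)(C)O1)C(=O)OC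
F5 | step 15 | angelate 23 with the 6,7-alkene of the octenyl chain as its 6,7-diol (C6 epimers) | CC(C)(O)C(O)CC[C@@](C)(O[Si](CC)(CC)CC)C[C@@H](OC(=O)/C(C)=C\C)[C@H]1C(=C)C(=O)O[C@H]1/C=C(\I)CO[Si](c2ccccc2)(c2ccccc2)C(C)(C)C
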